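Follow the flask slowly and keep one count beside the clock. Each Q made sets free one J, and X can take J up as D, so the charge of X over the charge of E, called C, is the share of E that can become Q while X still holds J. Reckoned as if X binds tightly, this flask has C = 10.0%.

all flasks: L 0.045 mM (held)

| run | E | X | remark | time |
|---|---|---|---|---|
| grey | 7.0 × 10⁻⁴ M | 0.050 mM | run made earlier |  |
| violet | 0.0011 M | 0.050 mM | run made earlier |  |
| flask | 5.0 × 10⁻⁴ M | 0.0500 mM |  | 6.0 min |

- grey (time / min: Q / %, E / %): 1.00: 0.7, 99.0; 2.00: 2.0, 97.7; 3.00: 3.5, 97.0; 4.00: 4.3, 96.4; 5.00: 4.3, 95.2
- violet (time / min: Q / %, E / %): 0.417: 0.2, 99.3; 0.667: 0.3, 99.0; 1.33: 0.6, 98.4; 2.50: 2.4, 97.8; 5.00: 5.2, 94.7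

(readings scatter by 0.3 percentage points)

1. amount of Q at 6.0 min, in percent of the E charged
2. the change that raises the amount of Q at 6.0 min, in percent of the E charged most ("none" if none brings more than 2 percentage points) (autumn / winter / none)
3. amount of Q at 6.0 min, in percent of the E charged, after autumn

- at the start none of Z is dissolved
- candidate steps: E + Z -> Q + J; E + Z + J -> Q + 2 J; L <-> Z; X + J <-> D

- autumn: doubling the saturation concentration of L, all else as stated
- winter: doubling the transfer coefficient of L, all else as stated

The zero of the scale is the case without J's help: with Z steady, the plain step is pseudo-first-order in E and gives equal percentages per minute at either charge. Violet holds 1.57 times grey's E, yet at 5.00 min the runs read 5.2% and 4.3% of Q, a pooled slope of 0.00950 /min.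

In the first instants Z starts from nothing and L fills it, too briefly to time against a scatter of 0.3 percentage points. Through the middle Q climbs along that slope while X turns into D. By this reckoning C is reached at 10.5 min, later than 6.0 min, so the flask ends near 5.70% with X still free. Violet's C is 4.55%, and its last Q reading stands past it. Autumn doubles the saturation concentration of L, so Z and the slope double too, giving 11.4%, beyond C, so this reckoning expects somewhat more. Winter doubles the transfer coefficient of L, which hastens the filling of Z but leaves its saturation level where it was, so this reckoning expects a gain of less than 2 points.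

The forecast gives 5.8%, names autumn, and gives 12% after it, on the ground “any autocatalysis is masked by the base”. Its first value stands slightly above this reckoning's 5.70%.

    E + Z → Q + J (k = 3.50 /M/s)
    E + Z + J → Q + 2 J (k = 1.30 × 10⁶ /M²/s)
    L ⇌ Z, rate k3*(csat - [Z]) (kL = 7.40 /s)
    X + J ⇌ D, settled at all times (K = 4.20 × 10⁷ /M)

The flask gives 5.53% of Q, and autumn gives 13.1%. At 6.00 min the flask keeps 45% of its X unbound, and C gives 44.7% from the Q made. A neighbour flask with 2.0 × 10⁻⁵ M of X has C = 4.00%; its Q reaches 14.0% at 6.00 min, past that C, with 0.047% of its X unbound.

Readings and results are simulated on assumed constants; scatter was added.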